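**Retrosynthetic overview**

- The target, 2-(4-hydroxyphenyl)ethyl tetracontanoate, is unmasked last by hydrogenolysis of its phenol benzyl ether.
- Key disconnection: C24–C25 of the acyl chain (numbered from the ester carbonyl), giving 1-iodohexadecane and a (15Z)-tetracos-15-enoyl (nervonoyl) ester. The bond is made by a nickel-hydride chain-walking (relay) hydroalkylation, a reductive union of two electrophile-level carbons: nickel enters at the C15=C16 alkene and couples at the C24 methyl terminus.
- Enabling feature: the acyl chain is unbranched, saturated and free of stereocentres, so the alkene is a traceless handle whose position does not matter. C24 is the only primary carbon of the natural C24 acid nervonic acid, and the ester carbonyl C1 lies 23 atoms away.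
- Ester C(=O)–O disconnection: nervonic acid plus 2-[4-(benzyloxy)phenyl]ethanol (Steglich).
- No ring is formed in the route; the only ring, the para-disubstituted benzene, is bought with the protected tyrosol.

Key step: step 2

Assumption: the acyl chain is read as the unbranched C40 (tetracontanoyl) chain, numbered C1 (ester carbonyl) to C40 (methyl); nervonic acid, 2-[4-(benzyloxy)phenyl]ethanol and 1-iodohexadecane are taken as commercial.

**Route**

Step 1
Reactants: 1 (15Z)-tetracos-15-enoic acid (nervonic acid); 2 2-[4-(benzyloxy)phenyl]ethanol
Product: 3 2-[4-(benzyloxy)phenyl]ethyl (15Z)-tetracos-15-enoate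
Conditions: DCC (1.1 equiv), DMAP (0.1 equiv), CH2Cl2, 0 °C to rt
Reagents that add atoms: none
Why: Steglich esterification, in which DCC activates the acid as the O-acylisourea and DMAP relays the acyl group to the primary alcohol of 2; the isolated Z-alkene and the benzyl ether are not touched.

Step 2
Reactants: 3 2-[4-(benzyloxy)phenyl]ethyl (15Z)-tetracos-15-enoate; 4 1-iodohexadecane
Product: 6 2-[4-(benzyloxy)phenyl]ethyl tetracontanoate, via terminal C24 alkylnickel species 5 (not isolated)
Conditions: 4 (2 equiv), NiI2·xH2O (10 mol%), bathocuproine (12 mol%), (MeO)2MeSiH (3 equiv), KF (3 equiv), DMA/THF 1:1, 30 °C, Ar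
Reagents that add atoms: none
Why: Proposed new method: a bathocuproine-ligated nickel hydride (from NiI2, the silane and fluoride) should add across the C15=C16 alkene of 3 and migrate along the chain by repeated β-hydride elimination and reinsertion, and of the equilibrating alkylnickels only the primary one at the C24 terminus (5) is unhindered enough to capture the hexadecyl radical formed from 4 by iodine abstraction, after which C(sp3)–C(sp3) reductive elimination from dialkylnickel(III) forms the C24–C25 bond and leaves C15 and C16 as CH2. The closest known reaction type is the NiH-catalysed reductive relay (chain-walking) hydroalkylation of short internal olefins with primary alkyl iodides, which is terminal-selective and regioconvergent, backed by long-range nickel and palladium chain walks to the methyl end of fatty chains in remote carboxylation and isomerising alkoxycarbonylation; what has not been shown is an eight-position walk followed by alkyl–alkyl coupling in a mid-chain unsaturated fatty ester that carries a second, ester-bearing chain end. Both carbons enter at the electrophile level (an alkene and an alkyl iodide) and are joined under net reduction by the silane, so the step is a reductive union of like-polarity partners that turns an unactivated CH3 into the junction CH2. No ring is closed and no stereocentre is formed, and the Z geometry of 3 is erased. The selectivity needed is C24 over the internal carbons and over C2/C3 next to the ester; it should be secured by C24 being the only primary carbon of the chain, by the 2,9-dimethyl groups of the ligand that retard coupling at secondary alkylnickels (including the α-ester one, thirteen migrations away against eight for C24) and by the excess of 4 that keeps capture of the primary alkylnickel fast. The benzyl ether prevents O-alkylation of the phenol by 4 under the fluoride conditions, and ester and ether are inert to the silane at this temperature.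

Step 3
Reactants: 6 2-[4-(benzyloxy)phenyl]ethyl tetracontanoate
Product: 7 2-(4-hydroxyphenyl)ethyl tetracontanoate
Conditions: H2 (1 atm), 10% Pd/C, EtOAc/THF, 40 °C
Reagents that add atoms: none
Why: Heterogeneous hydrogenolysis of the benzylic C–O bond of the aryl benzyl ether should free the phenol; the ester oxygen sits on a homobenzylic carbon and is not cleaved, and no other reducible group remains.

**Compound list**

1 | (15Z)-tetracos-15-enoic acid (nervonic acid) | CCCCCCCC/C=C\CCCCCCCCCCCCCC(=O)O | starting material
2 | 2-[4-(benzyloxy)phenyl]ethanol | OCCc1ccc(OCc2ccccc2)cc1 | starting material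
3 | 2-[4-(benzyloxy)phenyl]ethyl (15Z)-tetracos-15-enoate | CCCCCCCC/C=C\CCCCCCCCCCCCCC(=O)OCCc1ccc(OCc2ccccc2)cc1 | intermediate
4 | 1-iodohexadecane | CCCCCCCCCCCCCCCCI | starting material
5 | terminal C24 alkylnickel species, 2-[4-(benzyloxy)phenyl]ethyl 24-nickelatetracosanoate (bathocuproine on nickel not drawn) | [Ni]CCCCCCCCCCCCCCCCCCCCCCCC(=O)OCCc1ccc(OCc2ccccc2)cc1 | intermediate
6 | 2-[4-(benzyloxy)phenyl]ethyl tetracontanoate | CCCCCCCCCCCCCCCCCCCCCCCCCCCCCCCCCCCCCCCC(=O)OCCc1ccc(OCc2ccccc2)cc1 | intermediate
7 | 2-(4-hydroxyphenyl)ethyl tetracontanoate | CCCCCCCCCCCCCCCCCCCCCCCCCCCCCCCCCCCCCCCC(=O)OCCc1ccc(O)cc1 | target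

**Totals**

Total step count: 3. Longest linear sequence: 3 steps (1 → 3 → 6 → 7).

**Steps most likely to fail**

1. Step 2 (Proposed new method). The nickel hydride may couple before it has walked the eight positions to the chain end, giving branched alkylation at internal carbons. It may also walk toward the ester and be consumed there by conjugate reduction, giving only net hydrogenation of the alkene. Reduction and homocoupling of the iodide can outrun both. The fallback uses known chemistry only, sets out from 2 and comes back to the route at 6. Alcohol 2 is esterified (DCC, DMAP, CH2Cl2) with commercial 16-bromohexadecanoic acid to give 2-[4-(benzyloxy)phenyl]ethyl 16-bromohexadecanoate F1. F1 is joined by copper-catalysed Grignard–alkyl bromide coupling (Li2CuCl4 3 mol%, NMP, THF, 0 to 20 °C, ester tolerated) with oct-7-enylmagnesium bromide F2, made from commercial 8-bromooct-1-ene and magnesium. This gives 2-[4-(benzyloxy)phenyl]ethyl tetracos-23-enoate F3, which already has the alkene at C23=C24. The established anti-Markovnikov NiH hydroalkylation of a terminal alkene with a primary alkyl iodide (4, NiBr2·diglyme, 4,4'-di-tert-butyl-2,2'-bipyridine, (MeO)2MeSiH, KF, DMA, rt) then forms the same C24–C25 bond without any chain walk and should give 6.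

2. Step 3. Hydrogenolysis may stall because the waxy C40 ester is poorly soluble and because traces of iodide or nickel carried over from step 2 poison the palladium surface. The fallback avoids the protecting group altogether, sets out from 1 and comes back at 7. Fischer esterification of 1 (MeOH, cat. H2SO4) gives methyl (15Z)-tetracos-15-enoate F4. The relay hydroalkylation of step 2 with 4 should give methyl tetracontanoate F5. Saponification (LiOH, THF/H2O, reflux, then HCl) gives tetracontanoic acid F6. A chemoselective Mitsunobu esterification of F6 with commercial tyrosol (PPh3, DIAD, THF/toluene, 40 °C) activates only the primary alcohol, leaves the phenol free and should give 7 directly.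

3. Step 1. The O-acylisourea of the long-chain acid may rearrange to the unreactive N-acylurea before the alcohol attacks, so that the coupling is slow and the urea by-products are hard to remove from the waxy ester. The fallback sets out from 1 and 2 and comes back at 3. It activates the alcohol instead of the acid: Mitsunobu esterification (PPh3, DIAD, THF, 0 °C to rt), in which the carboxylate of 1 displaces the oxyphosphonium derived from 2 at its primary carbon. No new compound is made on the way (F0).

**Further compounds**

F1 | step 2 | 2-[4-(benzyloxy)phenyl]ethyl 16-bromohexadecanoate | BrCCCCCCCCCCCCCCCC(=O)OCCc1ccc(OCc2ccccc2)cc1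
F2 | step 2 | oct-7-enylmagnesium bromide | C=CCCCCCC[Mg]Br
F3 | step 2 | 2-[4-(benzyloxy)phenyl]ethyl tetracos-23-enoate | C=CCCCCCCCCCCCCCCCCCCCCCC(=O)OCCc1ccc(OCc2ccccc2)cc1
F4 | step 3 | methyl (15Z)-tetracos-15-enoate | CCCCCCCC/C=C\CCCCCCCCCCCCCC(=O)OC
F5 | step 3 | methyl tetracontanoate | CCCCCCCCCCCCCCCCCCCCCCCCCCCCCCCCCCCCCCCC(=O)OC
F6 | step 3 | tetracontanoic acid | CCCCCCCCCCCCCCCCCCCCCCCCCCCCCCCCCCCCCCCC(=O)O
F0 | step 1 | none | none
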